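## Retrosynthetic overview

1. Last step, both new rings at once: the azepine (N4–C5) and the fused butenolide are closed in one flask from a seco amino aldehyde and pyruvic acid. This copies the presumed biogenesis: croomine-type 5,6-enamine plus pyruvate, aldol at C6, lactonisation onto the C5 iminium, dehydration.
2. The seco precursor is a Boc/dioxolane-protected 2,5-trans-pyrrolidine bis-lactone; its C11 methyl comes from a carbamate-directed butenolide hydrogenation.
3. C9–C9a (quaternary C9): decarboxylative N-acyliminium formation from a 5-substituted proline, then a vinylogous Mannich reaction with a 5-alkyl-3-methyl-2-silyloxyfuran.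
4. C3–C14: vinylogous Mannich reaction of 3-methyl-2-silyloxyfuran with the N-acyliminium ion from Boc-L-pyroglutamate benzyl ester, then one hydrogenation that sets C16 and frees the acid.
5. Ring order: the pyrrolidine (chiral pool) and both γ-lactones (from 3-methylfuran-2(5H)-one) are carried in; azepine and fused butenolide are formed last.

Assumption: 2-(3-bromopropyl)-1,3-dioxolane is bought as a catalogue compound; croomine numbering is used (N4, C5 N,O-acetal, C6–C8, C9 spiro, C9a, C1–C3; spirolactone C10–C12; C3-lactone C14–C17), which makes the target 3S,5S,9S,9aS,11R,14S,16S.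

## Route

Step 1
Reactants: 1 3-methylfuran-2(5H)-one; 2 triisopropylsilyl trifluoromethanesulfonate
Product: 3 3-methyl-2-(triisopropylsilyloxy)furan
Conditions: TIPSOTf (1.1 equiv), Et3N (1.3 equiv), CH2Cl2, 0 °C to rt
Reagents that add atoms: triisopropylsilyl trifluoromethanesulfonate (2), CC(C)[Si](OS(=O)(=O)C(F)(F)F)(C(C)C)C(C)C
Why: Soft enolisation and O-silylation of the butenolide give the aromatic 2-silyloxyfuran (silyl dienol ether formation); no stereocentre is formed.

Step 2
Reactants: 3 3-methyl-2-(triisopropylsilyloxy)furan; 4 2-(3-bromopropyl)-1,3-dioxolane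
Product: 6 5-[3-(1,3-dioxolan-2-yl)propyl]-3-methyl-2-(triisopropylsilyloxy)furan, via 5-lithiofuran 5 (not isolated)
Conditions: s-BuLi (1.1 equiv), TMEDA, THF, −78 to 0 °C; then 4, −78 °C to rt
Reagents that add atoms: 2-(3-bromopropyl)-1,3-dioxolane (4), BrCCCC1OCCO1
Why: C5–H is the most acidic position of a 2-silyloxyfuran (α-lithiation of a furan) and the furyllithium is alkylated by the primary bromide (SN2) while the dioxolane is inert to organolithiums; no stereocentre is formed.

Step 3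
Reactants: 7 benzyl (2S)-1-(tert-butoxycarbonyl)-5-oxopyrrolidine-2-carboxylate; 3 3-methyl-2-(triisopropylsilyloxy)furan
Product: 9 benzyl (2S,5S)-1-Boc-5-[(2S)-4-methyl-5-oxo-2,5-dihydrofuran-2-yl]pyrrolidine-2-carboxylate, via hemiaminal 8 (not isolated)
Conditions: LiBHEt3 (1.1 equiv), THF, −78 °C, aq. NaHCO3 work-up (crude); then 3 (1.5 equiv), BF3·OEt2 (2 equiv), CH2Cl2, −78 °C
Reagents that add atoms: 3-methyl-2-(triisopropylsilyloxy)furan (3), Cc1ccoc1O[Si](C(C)C)(C(C)C)C(C)C
Why: Selective reduction of the Boc-activated lactam carbonyl gives the hemiaminal, which BF3 ionises to the N-acyliminium ion; the silyloxyfuran adds through its γ-carbon (vinylogous Mannich reaction) anti to the pseudoaxial benzyl ester (2,5-trans, C3 = S) and with the usual threo preference of five-membered N-acyliminium ions (C14 = S).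

Step 4
Reactants: 9 benzyl (2S,5S)-1-Boc-5-[(2S)-4-methyl-5-oxo-2,5-dihydrofuran-2-yl]pyrrolidine-2-carboxylate
Product: 10 (2S,5S)-1-Boc-5-[(2S,4S)-4-methyl-5-oxooxolan-2-yl]pyrrolidine-2-carboxylic acid
Conditions: H2 (1 atm), 10% Pd/C, EtOAc, rt
Reagents that add atoms: none
Why: Heterogeneous catalytic hydrogenation adds H2 to the butenolide face opposite the bulky N-Boc-pyrrolidinyl group on the γ-carbon, giving the cis-α-methyl-γ-lactone (C16 = S), and the same conditions cleave the benzyl ester by hydrogenolysis.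

Step 5
Reactants: 10 (2S,5S)-1-Boc-5-[(2S,4S)-4-methyl-5-oxooxolan-2-yl]pyrrolidine-2-carboxylic acid; 6 5-[3-(1,3-dioxolan-2-yl)propyl]-3-methyl-2-(triisopropylsilyloxy)furan
Product: 12 tert-butyl (2S,5S)-2-{(2S)-2-[3-(1,3-dioxolan-2-yl)propyl]-4-methyl-5-oxo-2,5-dihydrofuran-2-yl}-5-[(2S,4S)-4-methyl-5-oxooxolan-2-yl]pyrrolidine-1-carboxylate, via acetoxy aminal 11 (not isolated)
Conditions: PhI(OAc)2 (2 equiv), I2 (0.5 equiv), CH2Cl2, rt, visible light; aq. Na2S2O3 wash, dry (crude); then 6 (1.5 equiv), BF3·OEt2 (2 equiv), CH2Cl2, −78 °C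
Reagents that add atoms: 5-[3-(1,3-dioxolan-2-yl)propyl]-3-methyl-2-(triisopropylsilyloxy)furan (6), Cc1cc(CCCC2OCCO2)oc1O[Si](C(C)C)(C(C)C)C(C)C
Why: Radical oxidative decarboxylation with the trivalent iodine reagent and iodine (Suárez-type) converts the α-amino acid into the N,O-acetal acetate, whose N-acyliminium ion is attacked by the 5-substituted silyloxyfuran (vinylogous Mannich reaction) anti to the C3 lactone substituent (2,5-trans, C9a = S) and with threo topicity, creating the quaternary C9 (S), while the dioxolane is not ionised by BF3·OEt2 at −78 °C.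

Step 6
Reactants: 12 tert-butyl (2S,5S)-2-{(2S)-2-[3-(1,3-dioxolan-2-yl)propyl]-4-methyl-5-oxo-2,5-dihydrofuran-2-yl}-5-[(2S,4S)-4-methyl-5-oxooxolan-2-yl]pyrrolidine-1-carboxylate
Product: 13 tert-butyl (2S,5S)-2-{(2S,4R)-2-[3-(1,3-dioxolan-2-yl)propyl]-4-methyl-5-oxooxolan-2-yl}-5-[(2S,4S)-4-methyl-5-oxooxolan-2-yl]pyrrolidine-1-carboxylate
Conditions: H2 (4 bar), [Ir(cod)(PCy3)(py)]PF6 (10 mol%), CH2Cl2, rt
Reagents that add atoms: none
Why: Carbonyl-directed homogeneous hydrogenation with the cationic monovalent iridium complex: the Boc carbonyl binds iridium and delivers H2 to the butenolide face syn to the pyrrolidine (C9a side), overriding the steric bias and setting C11 = R (methyl cis to the C8 chain), while lactone, carbamate and dioxolane are untouched.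

Step 7
Reactants: 13 tert-butyl (2S,5S)-2-{(2S,4R)-2-[3-(1,3-dioxolan-2-yl)propyl]-4-methyl-5-oxooxolan-2-yl}-5-[(2S,4S)-4-methyl-5-oxooxolan-2-yl]pyrrolidine-1-carboxylate; 14 pyruvic acid
Product: 17 CNP0155196.1 (target), via amino aldehyde 15 (not isolated), via cyclic enamine 16 (not isolated)
Conditions: TFA/H2O (9:1), 0 °C to rt, evaporate; then pyruvic acid (5 equiv), pyridine (2 equiv), 4 Å MS, MeCN, 50 °C; NaHCO3 work-up
Reagents that add atoms: pyruvic acid (14), CC(=O)C(=O)O
Why: Proposed new method: acid removes Boc and the dioxolane, the freed secondary amine condenses with the δ-aldehyde to the seven-membered iminium/enamine, the enamine carbon C6 adds to the keto group of pyruvic acid (enamine aldol), the carboxylate closes on the C5 iminium and water is lost through the dienamine to give the fused butenolide N,O-acetal, with C5 set under thermodynamic control because the N,O-acetal equilibrates through the iminium carboxylate and is expected to settle as the natural 5S epimer (H-5 trans to H-9a); the closest known reaction types are the secondary-amine-mediated condensation of aldehydes with glyoxylic acid to 5-amino- and 5-hydroxybutenolides and amine-catalysed aldol additions to the keto group of pyruvates.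

## Compound list

1 | 3-methylfuran-2(5H)-one | CC1=CCOC1=O | starting material
2 | triisopropylsilyl trifluoromethanesulfonate | CC(C)[Si](OS(=O)(=O)C(F)(F)F)(C(C)C)C(C)C | starting material
3 | 3-methyl-2-(triisopropylsilyloxy)furan | Cc1ccoc1O[Si](C(C)C)(C(C)C)C(C)C | intermediate
4 | 2-(3-bromopropyl)-1,3-dioxolane | BrCCCC1OCCO1 | starting material
5 | 5-lithio-3-methyl-2-(triisopropylsilyloxy)furan (formed in the flask) | [Li]c1cc(C)c(O[Si](C(C)C)(C(C)C)C(C)C)o1 | intermediate
6 | 5-[3-(1,3-dioxolan-2-yl)propyl]-3-methyl-2-(triisopropylsilyloxy)furan | Cc1cc(CCCC2OCCO2)oc1O[Si](C(C)C)(C(C)C)C(C)C | intermediate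
7 | benzyl (2S)-1-(tert-butoxycarbonyl)-5-oxopyrrolidine-2-carboxylate (Boc-L-pyroglutamic acid benzyl ester) | CC(C)(C)OC(=O)N1C(=O)CC[C@H]1C(=O)OCc1ccccc1 | starting material
8 | benzyl (2S)-1-Boc-5-hydroxypyrrolidine-2-carboxylate, C5 epimers (formed in the flask) | CC(C)(C)OC(=O)N1C(O)CC[C@H]1C(=O)OCc1ccccc1 | intermediate
9 | benzyl (2S,5S)-1-Boc-5-[(2S)-4-methyl-5-oxo-2,5-dihydrofuran-2-yl]pyrrolidine-2-carboxylate | O=C(OCc1ccccc1)[C@@H]1CC[C@@H]([C@@H]2C=C(C)C(=O)O2)N1C(=O)OC(C)(C)C | intermediate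
10 | (2S,5S)-1-Boc-5-[(2S,4S)-4-methyl-5-oxooxolan-2-yl]pyrrolidine-2-carboxylic acid | OC(=O)[C@@H]1CC[C@@H]([C@@H]2C[C@H](C)C(=O)O2)N1C(=O)OC(C)(C)C | intermediate
11 | tert-butyl (5S)-2-acetoxy-5-[(2S,4S)-4-methyl-5-oxooxolan-2-yl]pyrrolidine-1-carboxylate, C2 epimers (formed in the flask) | CC(=O)OC1CC[C@@H]([C@@H]2C[C@H](C)C(=O)O2)N1C(=O)OC(C)(C)C | intermediate
12 | tert-butyl (2S,5S)-2-{(2S)-2-[3-(1,3-dioxolan-2-yl)propyl]-4-methyl-5-oxo-2,5-dihydrofuran-2-yl}-5-[(2S,4S)-4-methyl-5-oxooxolan-2-yl]pyrrolidine-1-carboxylate | O1CCOC1CCC[C@]1(C=C(C)C(=O)O1)[C@@H]1CC[C@@H]([C@@H]2C[C@H](C)C(=O)O2)N1C(=O)OC(C)(C)C | intermediate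
13 | tert-butyl (2S,5S)-2-{(2S,4R)-2-[3-(1,3-dioxolan-2-yl)propyl]-4-methyl-5-oxooxolan-2-yl}-5-[(2S,4S)-4-methyl-5-oxooxolan-2-yl]pyrrolidine-1-carboxylate | O1CCOC1CCC[C@]1(C[C@@H](C)C(=O)O1)[C@@H]1CC[C@@H]([C@@H]2C[C@H](C)C(=O)O2)N1C(=O)OC(C)(C)C | intermediate
14 | pyruvic acid (2-oxopropanoic acid) | CC(=O)C(=O)O | starting material
15 | 4-{(2S,4R)-4-methyl-2-[(2S,5S)-5-((2S,4S)-4-methyl-5-oxooxolan-2-yl)pyrrolidin-2-yl]-5-oxooxolan-2-yl}butanal (formed in the flask) | O=CCCC[C@]1(C[C@@H](C)C(=O)O1)[C@@H]1CC[C@@H]([C@@H]2C[C@H](C)C(=O)O2)N1 | intermediate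
16 | croomine-type 5,6-enamine: (3S,9S,9aS,11R,14S,16S) pyrrolo[1,2-a]azepine with N4–C5=C6, C9 spirolactone and C3 lactone (formed in the flask) | C1=CCC[C@]2(C[C@@H](C)C(=O)O2)[C@@H]2CC[C@@H]([C@@H]3C[C@H](C)C(=O)O3)N12 | intermediate
17 | CNP0155196.1: (3S,5S,9S,9aS,11R,14S,16S) croomine skeleton with an α-methylbutenolide fused across C5–C6 through the C5 N,O-acetal | CC1=C2CC[C@]3(C[C@@H](C)C(=O)O3)[C@@H]3CC[C@@H]([C@@H]4C[C@H](C)C(=O)O4)N3[C@H]2OC1=O | target

## Step count and risks

Total step count: 7. Longest linear sequence: 6 steps (steps 1, 3, 4, 5, 6, 7, from 3-methylfuran-2(5H)-one).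

**Most likely to fail, first: step 7.** Pyruvic acid may act as the enol donor toward the C5 iminium instead of as the acceptor, and the C5 epimer ratio is presumed, not known. The fallback sets out from 15, made from 13 by the same acid treatment. The salt is free-based and dried azeotropically to isolate the cyclic enamine 16. Under aprotic conditions 16 is used as a Stork-type nucleophile toward ethyl pyruvate (neat or in MeCN, rt), giving the enamine hydroxy ester F1. Warm aqueous HCl then dehydrates F1 through the dienamine, hydrolyses the conjugated iminium and lactonises the resulting (Z)-γ-oxo enoate to the ring-opened 5-hydroxybutenolide amine F2 (as its salt). Neutralisation and azeotropic removal of water close the azepine by pseudoacid–amine condensation, and the route is rejoined at 17.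

**Second: step 5.** Forming the quaternary C9 next to a 5-substituted N-acyliminium ion may give poor threo/trans selectivity and yield. The fallback reverses the order of the two Mannich reactions, so that the quaternary centre is made on the ester-bearing iminium ion and the easy addition comes last. It sets out from 8. With 6 and BF3·OEt2 at −78 °C, 8 gives the benzyl ester butenolide F3 (addition anti to the ester). Hydrogenation directed by the carbamate with [Ir(cod)(PCy3)(py)]PF6 gives the saturated (4R)-lactone benzyl ester F4. H2 over 10% Pd/C frees the carboxylic acid F5. PhI(OAc)2/I2 converts F5 into the N,O-acetal acetate F6. Furan 3 and BF3·OEt2 then add anti to the large quaternary substituent to give the bis-lactone butenolide F7. H2 over 10% Pd/C reduces F7 from the face opposite the pyrrolidine, and the route is rejoined at 13.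

**Third: step 6.** The carbamate may not direct well enough over a seven-membered chelate, and undirected reduction would give the C11 epimer. The fallback sets out from 12. Anhydrous TFA in CH2Cl2 at 0 °C removes only the Boc group and gives the free amine butenolide F8. Hydrogenation over 5% Rh/C in EtOAc uses the basic nitrogen as a haptophilic anchor and delivers hydrogen from the C9a face, giving the saturated amino acetal F9. Aqueous TFA then unmasks the aldehyde, and the route is rejoined at 15 inside step 7.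

Further compounds
F1 | step 7 | ethyl 2-hydroxy-2-(C6 of enamine 16)propanoate, the C6 aldol adduct of 16 and ethyl pyruvate (carbinol epimers) | C1=C(C(C)(O)C(=O)OCC)CC[C@]2(C[C@@H](C)C(=O)O2)[C@@H]2CC[C@@H]([C@@H]3C[C@H](C)C(=O)O3)N12
F2 | step 7 | 5-hydroxy-3-methyl-4-(2-{(2S,4R)-4-methyl-2-[(2S,5S)-5-((2S,4S)-4-methyl-5-oxooxolan-2-yl)pyrrolidin-2-yl]-5-oxooxolan-2-yl}ethyl)furan-2(5H)-one | CC1=C(CC[C@]2(C[C@@H](C)C(=O)O2)[C@@H]2CC[C@@H]([C@@H]3C[C@H](C)C(=O)O3)N2)C(O)OC1=O
F3 | step 5 | benzyl (2S,5S)-1-Boc-5-{(2S)-2-[3-(1,3-dioxolan-2-yl)propyl]-4-methyl-5-oxo-2,5-dihydrofuran-2-yl}pyrrolidine-2-carboxylate | O1CCOC1CCC[C@]1(C=C(C)C(=O)O1)[C@@H]1CC[C@@H](C(=O)OCc2ccccc2)N1C(=O)OC(C)(C)C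
F4 | step 5 | benzyl (2S,5S)-1-Boc-5-{(2S,4R)-2-[3-(1,3-dioxolan-2-yl)propyl]-4-methyl-5-oxooxolan-2-yl}pyrrolidine-2-carboxylate | O1CCOC1CCC[C@]1(C[C@@H](C)C(=O)O1)[C@@H]1CC[C@@H](C(=O)OCc2ccccc2)N1C(=O)OC(C)(C)C
F5 | step 5 | (2S,5S)-1-Boc-5-{(2S,4R)-2-[3-(1,3-dioxolan-2-yl)propyl]-4-methyl-5-oxooxolan-2-yl}pyrrolidine-2-carboxylic acid | O1CCOC1CCC[C@]1(C[C@@H](C)C(=O)O1)[C@@H]1CC[C@@H](C(=O)O)N1C(=O)OC(C)(C)C
F6 | step 5 | tert-butyl (2S)-5-acetoxy-2-{(2S,4R)-2-[3-(1,3-dioxolan-2-yl)propyl]-4-methyl-5-oxooxolan-2-yl}pyrrolidine-1-carboxylate (C5 epimers) | O1CCOC1CCC[C@]1(C[C@@H](C)C(=O)O1)[C@@H]1CCC(OC(C)=O)N1C(=O)OC(C)(C)C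
F7 | step 5 | tert-butyl (2S,5S)-2-{(2S,4R)-2-[3-(1,3-dioxolan-2-yl)propyl]-4-methyl-5-oxooxolan-2-yl}-5-[(2S)-4-methyl-5-oxo-2,5-dihydrofuran-2-yl]pyrrolidine-1-carboxylate | O1CCOC1CCC[C@]1(C[C@@H](C)C(=O)O1)[C@@H]1CC[C@@H]([C@@H]2C=C(C)C(=O)O2)N1C(=O)OC(C)(C)C
F8 | step 6 | (5S)-5-[3-(1,3-dioxolan-2-yl)propyl]-3-methyl-5-{(2S,5S)-5-[(2S,4S)-4-methyl-5-oxooxolan-2-yl]pyrrolidin-2-yl}furan-2(5H)-one | O1CCOC1CCC[C@]1(C=C(C)C(=O)O1)[C@@H]1CC[C@@H]([C@@H]2C[C@H](C)C(=O)O2)N1
F9 | step 6 | (3R,5S)-5-[3-(1,3-dioxolan-2-yl)propyl]-3-methyl-5-{(2S,5S)-5-[(2S,4S)-4-methyl-5-oxooxolan-2-yl]pyrrolidin-2-yl}oxolan-2-one | O1CCOC1CCC[C@]1(C[C@@H](C)C(=O)O1)[C@@H]1CC[C@@H]([C@@H]2C[C@H](C)C(=O)O2)N1
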